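With the lactone carbonyl as C1 and the chain counted through C2H2, the peroxy methine C3, the lactone carbinol C4 and C5H2 to the quaternary peroxy carbon C6, the two distant stereocentres C3 and C6 of the 1,2-dioxane ring touch each other only via O–O. Each is therefore made in its own fragment, the fragments are married at oxygen, and the dioxane is disconnected at C4–C5, which as an alkene holds no stereochemistry. One ring-closing metathesis of an acyclic peroxide carrying a vinyl group on C6 and an isopropenyl group on C3 builds the six-membered peroxide ring. It also places the C4=C5 alkene where the C1 acid can lactonise, C3 dictating C4.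

Key step: step 13

Remark on labels: O1 is the peroxide oxygen on C6 and O2 the one on C3. C1–C6, O1 and O2 are used in the names of 16–26 and 32.
Remark on protecting groups: the chain terminus is carried as a TBDPS ether rather than a TBS ether. Phosphomolybdic acid, the catalyst of step 4, is itself a reagent for cleaving TBS ethers. C1 stays at the alcohol level (PMB ether) until after ring closure, because a β-peroxy carbonyl group would not survive the basic steps 10 and 12. The carbon skeletons of 18 and 19 are unaffected.
Assumption: commercial (2E,4E)-hepta-2,4-dienal is distilled and taken as the geometrically pure E,E isomer.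

Step 1
Reactants: 1 undec-10-yn-1-ol
Product: 2 tert-butyl(diphenyl)(undec-10-yn-1-yloxy)silane
Conditions: TBDPSCl, imidazole, CH2Cl2, 0 °C to rt
Reagents that add atoms: tert-butyl(chloro)diphenylsilane CC(C)(C)[Si](Cl)(c1ccccc1)c1ccccc1
Why: Imidazole-promoted silylation of a primary alcohol is routine, and the TBDPS ether is inert to organoalanes, butyllithium and the acidic peroxide medium of step 4.

Step 2
Reactants: 2 TBDPS ether of undec-10-yn-1-ol
Product: 5 (E)-12-[(tert-butyldiphenylsilyl)oxy]-3-methyldodec-2-en-1-ol, via alkenyldimethylalane 3 (not isolated), via lithium alkenylaluminate 4 (not isolated)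
Conditions: Me3Al, Cp2ZrCl2 (cat.), CH2Cl2, 0 °C to rt; concentrate; n-BuLi, hexane/THF, −78 to 0 °C; (CH2O)n, rt; aq. work-up
Reagents that add atoms: trimethylaluminium C[Al](C)C; paraformaldehyde (as formaldehyde) C=O
Why: Negishi zirconium-catalysed carboalumination adds methyl and aluminium syn across the terminal alkyne with the metal at the terminus, and hydroxymethylation of the derived aluminate proceeds with retention, which fixes the E geometry that step 3 translates into configuration at C6.

Step 3
Reactants: 5 (E)-allylic alcohol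
Product: 6 [(2R,3R)-3-{9-[(tert-butyldiphenylsilyl)oxy]nonyl}-3-methyloxiran-2-yl]methanol
Conditions: Ti(OiPr)4 (cat.), D-(−)-DIPT (cat.), t-BuOOH, 4 Å MS, CH2Cl2, −20 °C
Reagents that add atoms: tert-butyl hydroperoxide CC(C)(C)OO
Why: Katsuki–Sharpless asymmetric epoxidation of a geraniol-type (E)-3-methylalk-2-en-1-ol with the D-(−)-tartrate should deliver the (2R,3R)-epoxide, so the future C6 is set in the configuration opposite to the one finally needed.

Step 4
Reactants: 6 (2R,3R)-epoxy alcohol
Product: 7 (2R,3S)-12-[(tert-butyldiphenylsilyl)oxy]-3-hydroperoxy-3-methyldodecane-1,2-diol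
Conditions: anhydrous H2O2 (ca. 10 equiv in Et2O), H3PMo12O40 (3 mol %), 0 °C to rt
Reagents that add atoms: hydrogen peroxide OO
Why: In this acid-catalysed perhydrolysis of a trisubstituted epoxide the activated oxirane opens at its tertiary carbon by backside attack of H2O2, so C6 is inverted to S; a product of retention would be a diastereomer, because the neighbouring carbinol centre is still present, and could be removed by chromatography.

Step 5
Reactants: 8 propane-1,3-diol
Product: 9 3-[(4-methoxybenzyl)oxy]propan-1-ol
Conditions: NaH (1 equiv), PMBCl (1 equiv), Bu4NI (cat.), THF/DMF, 0 °C to rt, diol in threefold excess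
Reagents that add atoms: 4-methoxybenzyl chloride COc1ccc(CCl)cc1
Why: Williamson etherification with the cheap diol in excess statistically favours the mono-ether.

Step 6
Reactants: 9 mono-PMB ether
Product: 10 3-[(4-methoxybenzyl)oxy]propanal
Conditions: TEMPO (10 mol %), PhI(OAc)2, CH2Cl2, rt
Reagents that add atoms: none
Why: Oxoammonium oxidation stops at the aldehyde in the absence of water, and its base-free medium avoids β-elimination of 4-methoxybenzyl alcohol.

Step 7
Reactants: 10 3-[(4-methoxybenzyl)oxy]propanal; 11 2-bromopropene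
Product: 13 rac-5-[(4-methoxybenzyl)oxy]-2-methylpent-1-en-3-ol, via isopropenylmagnesium bromide 12 (not isolated)
Conditions: 11, Mg, THF, reflux; then 10, −78 to 0 °C; aq. work-up
Reagents that add atoms: none
Why: Grignard 1,2-addition to an unhindered aldehyde builds the C3–C4 bond, and no stereocontrol is sought because the next step resolves the carbinol.

Step 8
Reactants: 13 racemic allylic alcohol
Product: 14 (R)-5-[(4-methoxybenzyl)oxy]-2-methylpent-1-en-3-ol
Conditions: Ti(OiPr)4, L-(+)-DIPT, t-BuOOH (0.6 equiv), 4 Å MS, CH2Cl2, −20 °C, to slightly over half conversion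
Reagents that add atoms: none
Why: In the Sharpless kinetic resolution with L-(+)-DIPT the (S)-enantiomer of a secondary allylic alcohol is epoxidised far faster (erythro product), so the alcohol left behind should be the (R)-enantiomer in high enantiomeric purity.

Step 9
Reactants: 14 (R)-allylic alcohol
Product: 15 (R)-5-[(4-methoxybenzyl)oxy]-2-methylpent-1-en-3-yl methanesulfonate
Conditions: MsCl, Et3N, CH2Cl2, −20 °C; cold aq. work-up, used at once
Reagents that add atoms: methanesulfonyl chloride CS(=O)(=O)Cl
Why: Sulfonylation occurs at oxygen and leaves the C–O bond and the R configuration untouched, and the methyl group sits on the nodal central carbon of the allyl system and so gives no extra push towards ionisation.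

Step 10
Reactants: 7 (2R,3S)-hydroperoxy diol; 15 (R)-allylic mesylate
Product: 16 (2R,3S)-12-[(tert-butyldiphenylsilyl)oxy]-3-({(3S)-5-[(4-methoxybenzyl)oxy]-2-methylpent-1-en-3-yl}peroxy)-3-methyldodecane-1,2-diol
Conditions: 7, CsOH·H2O (0.95 equiv), DMF, 0 °C; then 15 (1.3 equiv), 0 °C
Reagents that add atoms: none
Why: In this Williamson-type O-alkylation of a hydroperoxide the caesium peroxide, far easier to form than an alkoxide and an α-effect nucleophile, displaces the secondary mesylate by SN2 with inversion, turning (R)-15 into the (S)-configured C3–O2 bond while C6 is untouched; enantiomeric leakage in either partner ends up as a separable diastereomer.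

Step 11
Reactants: 16 peroxy diol
Product: 17 (2S)-11-[(tert-butyldiphenylsilyl)oxy]-2-({(3S)-5-[(4-methoxybenzyl)oxy]-2-methylpent-1-en-3-yl}peroxy)-2-methylundecanal
Conditions: NaIO4, THF/pH 7 buffer, 0 °C to rt
Reagents that add atoms: none
Why: Malaprade glycol cleavage is neutral and specific for the 1,2-diol, and it leaves a non-enolisable aldehyde (the future C5) on quaternary C6, so nothing can epimerise.

Step 12
Reactants: 17 α-peroxy aldehyde
Product: 18 tert-butyl{[(10S)-10-({(3S)-5-[(4-methoxybenzyl)oxy]-2-methylpent-1-en-3-yl}peroxy)-10-methyldodec-11-en-1-yl]oxy}diphenylsilane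
Conditions: Ph3PCH3Br, KHMDS, THF, 0 °C; then 17, −78 to 0 °C
Reagents that add atoms: methyltriphenylphosphonium bromide C[P+](c1ccccc1)(c1ccccc1)c1ccccc1.[Br-]
Why: In this Wittig methylenation the ylide adds to the non-enolisable aldehyde at low temperature much faster than it could deprotonate C3–H, and dialkyl peroxides tolerate phosphoranes because no free phosphine is present.

Step 13
Reactants: 18 tertiary–secondary bis-allylic dialkyl peroxide
Product: 19 (3S,6S)-6-{9-[(tert-butyldiphenylsilyl)oxy]nonyl}-3-{2-[(4-methoxybenzyl)oxy]ethyl}-4,6-dimethyl-3,6-dihydro-1,2-dioxine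
Conditions: Hoveyda–Grubbs II (2 × 5 mol %), 1,4-benzoquinone (20 mol %), CH2Cl2 (2 mM), 40 °C, Ar sparge
Reagents that add atoms: none
Why: The reaction follows the Chauvin [2+2]/retro-[2+2] cycle: ruthenium should enter at the less substituted alkene, the vinyl group on C6, and the C5 alkylidene so formed adds across the isopropenyl C=C of the same molecule, the metallacyclobutane collapsing to the C4=C5 double bond and a ruthenium methylidene that carries the chain with loss of ethylene. The closest known reaction type is the ring-closing metathesis of unsaturated dialkyl peroxides to 3,6-dihydro-1,2-dioxines, in which the O–O bond behaves as a spectator towards ruthenium alkylidenes. The single ring formed, the six-membered 1,2-dioxine, is closed at carbon in the 1,7-diene-to-cyclohexene mode, the four-atom C6–O1–O2–C3 tether ending up inside the ring and the new alkene endocyclic and necessarily Z. No stereocentre is created, and since no bond to C3 or C6 is made or broken both configurations pass unchanged into 19. The step needs cyclisation to beat dimerisation and alkene migration: full substitution at C6 (Thorpe–Ingold effect), the skewed peroxide dihedral, 2 mM dilution and ethylene removal favour closure, both alkenes are too hindered to homodimerise readily, and benzoquinone intercepts ruthenium hydrides.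

Step 14
Reactants: 19 dihydrodioxine PMB ether
Product: 20 2-[(3S,6S)-6-{9-[(tert-butyldiphenylsilyl)oxy]nonyl}-4,6-dimethyl-3,6-dihydro-1,2-dioxin-3-yl]ethanol
Conditions: DDQ, CH2Cl2/pH 7 buffer, 0 °C
Reagents that add atoms: none
Why: Oxidative PMB cleavage starts with electron transfer from the anisyl ring and is orthogonal to the silyl ether, the trisubstituted alkene and the peroxide.

Step 15
Reactants: 20 primary alcohol
Product: 22 [(3S,6S)-6-{9-[(tert-butyldiphenylsilyl)oxy]nonyl}-4,6-dimethyl-3,6-dihydro-1,2-dioxin-3-yl]acetic acid, via β-peroxy aldehyde 21 (not isolated)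
Conditions: TEMPO (20 mol %), PhI(OAc)2 (2.5 equiv), MeCN/H2O, rt
Reagents that add atoms: water O
Why: Oxoammonium oxidation in aqueous acetonitrile carries the alcohol through the aldehyde hydrate to the acid at slightly acidic pH, so the β-peroxy aldehyde never meets a base and cannot eliminate.

Step 16
Reactants: 22 dihydrodioxinylacetic acid
Product: 23 (3S,4R,5S,6S)-5-iodo peroxylactone: cis-fused γ-lactone/1,2-dioxane with 4-CH3 and 5-I anti to the lactone oxygen and the TBDPS-oxynonyl chain on C6
Conditions: I2, NaHCO3, MeCN, 0 °C, dark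
Reagents that add atoms: iodine II
Why: In this iodolactonisation reversible iodonium formation on C4=C5 is followed by 5-exo, Markovnikov attack of the carboxylate at tertiary C4, which can only come from the ring face that carries C2, so C3 sets C4 as a cis-fused lactone with iodine anti on C5; the metal-free route is preferred to cobalt-hydride hydrofunctionalisation because Co(II) complexes cleave 3,6-dihydro-1,2-dioxines.

Step 17
Reactants: 23 iodolactone
Product: 24 (3S,4S,6S)-6-{9-[(tert-butyldiphenylsilyl)oxy]nonyl}-4,6-dimethyl peroxylactone (cis-fused γ-lactone/1,2-dioxane)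
Conditions: Bu3SnH (0.2 M), Et3B (cat.), air, toluene, 0 °C to rt
Reagents that add atoms: none
Why: In this tin hydride radical dehalogenation iodine abstraction is extremely fast and the C5 radical is quenched by concentrated stannane before it can attack O1, an attack that the ring geometry (C5···O1–O2 far from collinear) disfavours anyway; the C5 centre vanishes and C3, C4 and C6 are untouched.

Step 18
Reactants: 24 peroxylactone silyl ether
Product: 25 (3S,4S,6S)-6-(9-hydroxynonyl)-4,6-dimethyl peroxylactone
Conditions: HF·pyridine, pyridine, THF, 0 °C to rt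
Reagents that add atoms: none
Why: Fluoride-driven desilylation under mildly acidic conditions spares the base-sensitive β-peroxy lactone, which basic TBAF might open.

Step 19
Reactants: 25 primary alcohol
Product: 26 9-[(3S,4S,6S)-4,6-dimethyl peroxylactone-6-yl]nonanal
Conditions: Dess–Martin periodinane, CH2Cl2, 0 °C to rt
Reagents that add atoms: none
Why: Dess–Martin oxidation is neutral, stops at the aldehyde and does not interact with lactone or peroxide.

Step 20
Reactants: 27 (2E,4E)-hepta-2,4-dienal
Product: 28 (2E,4E)-hepta-2,4-dien-1-ol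
Conditions: NaBH4, MeOH, 0 °C
Reagents that add atoms: none
Why: Borohydride reduces dienals by clean 1,2-addition and leaves both alkene geometries intact.

Step 21
Reactants: 28 dienol
Product: 29 (2E,4E)-1-bromohepta-2,4-diene
Conditions: PBr3 (0.4 equiv), Et2O, −10 °C, dark; used crude
Reagents that add atoms: phosphorus tribromide BrP(Br)Br
Why: Bromination of a primary dienylic alcohol through its phosphite ester is a direct SN2 process at low temperature, so the conjugated E,E system is neither transposed nor isomerised.

Step 22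
Reactants: 29 dienyl bromide
Product: 30 diethyl [(2E,4E)-hepta-2,4-dien-1-yl]phosphonate
Conditions: P(OEt)3 (neat), 100 °C, EtBr distilled off
Reagents that add atoms: triethyl phosphite CCOP(OCC)OCC
Why: The Michaelis–Arbuzov reaction of a primary allylic-type bromide proceeds at the terminal carbon and is driven by loss of volatile bromoethane.

Step 23
Reactants: 26 peroxylactone aldehyde; 30 dienylphosphonate
Product: 32 (3S,4S,6S)-6-[(9E,11E,13E)-hexadeca-9,11,13-trien-1-yl]-4,6-dimethyl peroxylactone (CNP0229098.1), via lithiated dienylphosphonate 31 (not isolated)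
Conditions: 30 (1.3 equiv), LiHMDS (1.2 equiv), THF, −78 °C; then 26, −78 to 0 °C; pH 7 buffer
Reagents that add atoms: none
Why: In this Horner–Wadsworth–Emmons olefination the preformed carbanion adds to the aldehyde at −78 °C faster than it enolises the lactone, phosphate loss from the equilibrated adduct should give the new (E)-alkene and the two (E)-alkenes of 30 are retained; should transient β-elimination of O2 from C3 occur, re-addition can only rebuild the cis-fused ring, so no stereocentre is at risk.

Compound list
1 | undec-10-yn-1-ol | C#CCCCCCCCCCO | starting material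
2 | tert-butyl(diphenyl)(undec-10-yn-1-yloxy)silane | C#CCCCCCCCCCO[Si](c1ccccc1)(c1ccccc1)C(C)(C)C | intermediate
3 | {(1E)-11-[(tert-butyldiphenylsilyl)oxy]-2-methylundec-1-en-1-yl}dimethylalane | CC(C)(C)[Si](c1ccccc1)(c1ccccc1)OCCCCCCCCC/C(C)=C/[Al](C)C | intermediate (not isolated)
4 | lithium butyl{(1E)-11-[(tert-butyldiphenylsilyl)oxy]-2-methylundec-1-en-1-yl}dimethylaluminate | CC(C)(C)[Si](c1ccccc1)(c1ccccc1)OCCCCCCCCC/C(C)=C/[Al-](C)(C)CCCC.[Li+] | intermediate (not isolated)
5 | (E)-12-[(tert-butyldiphenylsilyl)oxy]-3-methyldodec-2-en-1-ol | CC(C)(C)[Si](c1ccccc1)(c1ccccc1)OCCCCCCCCC/C(C)=C/CO | intermediate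
6 | [(2R,3R)-3-{9-[(tert-butyldiphenylsilyl)oxy]nonyl}-3-methyloxiran-2-yl]methanol | CC(C)(C)[Si](c1ccccc1)(c1ccccc1)OCCCCCCCCC[C@@]1(C)O[C@@H]1CO | intermediate
7 | (2R,3S)-12-[(tert-butyldiphenylsilyl)oxy]-3-hydroperoxy-3-methyldodecane-1,2-diol | CC(C)(C)[Si](c1ccccc1)(c1ccccc1)OCCCCCCCCC[C@](C)(OO)[C@H](O)CO | intermediate
8 | propane-1,3-diol | OCCCO | starting material
9 | 3-[(4-methoxybenzyl)oxy]propan-1-ol | COc1ccc(COCCCO)cc1 | intermediate
10 | 3-[(4-methoxybenzyl)oxy]propanal | COc1ccc(COCCC=O)cc1 | intermediate
11 | 2-bromopropene | CC(Br)=C | starting material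
12 | isopropenylmagnesium bromide | CC(=C)[Mg]Br | intermediate (not isolated)
13 | rac-5-[(4-methoxybenzyl)oxy]-2-methylpent-1-en-3-ol | CC(=C)C(O)CCOCc1ccc(OC)cc1 | intermediate
14 | (R)-5-[(4-methoxybenzyl)oxy]-2-methylpent-1-en-3-ol | CC(=C)[C@H](O)CCOCc1ccc(OC)cc1 | intermediate
15 | (R)-5-[(4-methoxybenzyl)oxy]-2-methylpent-1-en-3-yl methanesulfonate | CC(=C)[C@H](OS(C)(=O)=O)CCOCc1ccc(OC)cc1 | intermediate
16 | (2R,3S)-12-[(tert-butyldiphenylsilyl)oxy]-3-({(3S)-5-[(4-methoxybenzyl)oxy]-2-methylpent-1-en-3-yl}peroxy)-3-methyldodecane-1,2-diol | CC(C)(C)[Si](c1ccccc1)(c1ccccc1)OCCCCCCCCC[C@](C)(OO[C@@H](CCOCc1ccc(OC)cc1)C(C)=C)[C@H](O)CO | intermediate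
17 | (2S)-11-[(tert-butyldiphenylsilyl)oxy]-2-({(3S)-5-[(4-methoxybenzyl)oxy]-2-methylpent-1-en-3-yl}peroxy)-2-methylundecanal | CC(C)(C)[Si](c1ccccc1)(c1ccccc1)OCCCCCCCCC[C@@](C)(C=O)OO[C@@H](CCOCc1ccc(OC)cc1)C(C)=C | intermediate
18 | tert-butyl{[(10S)-10-({(3S)-5-[(4-methoxybenzyl)oxy]-2-methylpent-1-en-3-yl}peroxy)-10-methyldodec-11-en-1-yl]oxy}diphenylsilane (metathesis precursor) | CC(C)(C)[Si](c1ccccc1)(c1ccccc1)OCCCCCCCCC[C@@](C)(C=C)OO[C@@H](CCOCc1ccc(OC)cc1)C(C)=C | intermediate
19 | (3S,6S)-6-{9-[(tert-butyldiphenylsilyl)oxy]nonyl}-3-{2-[(4-methoxybenzyl)oxy]ethyl}-4,6-dimethyl-3,6-dihydro-1,2-dioxine (metathesis product) | CC(C)(C)[Si](c1ccccc1)(c1ccccc1)OCCCCCCCCC[C@@]1(C)C=C(C)[C@H](CCOCc2ccc(OC)cc2)OO1 | intermediate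
20 | 2-[(3S,6S)-6-{9-[(tert-butyldiphenylsilyl)oxy]nonyl}-4,6-dimethyl-3,6-dihydro-1,2-dioxin-3-yl]ethanol | CC(C)(C)[Si](c1ccccc1)(c1ccccc1)OCCCCCCCCC[C@@]1(C)C=C(C)[C@H](CCO)OO1 | intermediate
21 | [(3S,6S)-6-{9-[(tert-butyldiphenylsilyl)oxy]nonyl}-4,6-dimethyl-3,6-dihydro-1,2-dioxin-3-yl]acetaldehyde | CC(C)(C)[Si](c1ccccc1)(c1ccccc1)OCCCCCCCCC[C@@]1(C)C=C(C)[C@H](CC=O)OO1 | intermediate (not isolated)
22 | [(3S,6S)-6-{9-[(tert-butyldiphenylsilyl)oxy]nonyl}-4,6-dimethyl-3,6-dihydro-1,2-dioxin-3-yl]acetic acid | CC(C)(C)[Si](c1ccccc1)(c1ccccc1)OCCCCCCCCC[C@@]1(C)C=C(C)[C@H](CC(=O)O)OO1 | intermediate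
23 | (3S,4R,5S,6S)-5-iodo peroxylactone, TBDPS ether (cis-fused γ-lactone/1,2-dioxane, I anti to lactone O) | CC(C)(C)[Si](c1ccccc1)(c1ccccc1)OCCCCCCCCC[C@@]1(C)[C@@H](I)[C@]2(C)OC(=O)C[C@@H]2OO1 | intermediate
24 | (3S,4S,6S)-peroxylactone, TBDPS ether | CC(C)(C)[Si](c1ccccc1)(c1ccccc1)OCCCCCCCCC[C@@]1(C)C[C@]2(C)OC(=O)C[C@@H]2OO1 | intermediate
25 | (3S,4S,6S)-6-(9-hydroxynonyl)-4,6-dimethyl peroxylactone | OCCCCCCCCC[C@@]1(C)C[C@]2(C)OC(=O)C[C@@H]2OO1 | intermediate
26 | 9-[(3S,4S,6S)-4,6-dimethyl peroxylactone-6-yl]nonanal | O=CCCCCCCCC[C@@]1(C)C[C@]2(C)OC(=O)C[C@@H]2OO1 | intermediate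
27 | (2E,4E)-hepta-2,4-dienal | CC/C=C/C=C/C=O | starting material
28 | (2E,4E)-hepta-2,4-dien-1-ol | CC/C=C/C=C/CO | intermediate
29 | (2E,4E)-1-bromohepta-2,4-diene | CC/C=C/C=C/CBr | intermediate
30 | diethyl [(2E,4E)-hepta-2,4-dien-1-yl]phosphonate | CC/C=C/C=C/CP(=O)(OCC)OCC | intermediate
31 | lithium salt of the α-carbanion of 30 | [Li+].CC/C=C/C=C/[CH-]P(=O)(OCC)OCC | intermediate (not isolated)
32 | (3S,4S,6S)-6-[(9E,11E,13E)-hexadeca-9,11,13-trien-1-yl]-4,6-dimethyl peroxylactone, CNP0229098.1 | CC/C=C/C=C/C=C/CCCCCCCC[C@@]1(C)C[C@]2(C)OC(=O)C[C@@H]2OO1 | target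

Total step count: 23.
Longest linear sequence: 16 steps (8 to 32: steps 5–19 and 23). The branch from 1 counts 15 steps and the phosphonate branch 4.

Steps most likely to fail

Step 13 (ring-closing metathesis). The catalyst may load only sluggishly on the vinyl group next to fully substituted C6. Catalyst decay, hydride-induced alkene migration or O–O cleavage by ruthenium decomposition products could then overtake ring closure. The fallback is a relay ring-closing metathesis that sets out from aldehyde 17. This aldehyde is olefinated with the ylide of hex-5-en-1-yl(triphenyl)phosphonium bromide, in place of the methylene ylide, to give the relay substrate (10S,11Z)-heptadeca-11,16-dienyl peroxide F1. Ruthenium then enters at the unhindered terminal alkene, expels cyclopentene and is thereby delivered onto C5, from where it closes onto the isopropenyl group. The sequence comes back to the route at 19.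

Step 10 (peroxide alkylation). The bulky peroxide anion may attack the terminal methylene in the SN2′ sense. The allylic mesylate may partly ionise, with erosion of configuration at C3, or the base may fragment the β-hydroxy hydroperoxide. The fallback reverses the polarity, so that the C3–O bond is never broken and no base is used, and it sets out from epoxy alcohol 6. Commercial 4-methylpent-3-en-1-ol is converted (NaH, PMBCl) into 1-methoxy-4-{[(4-methylpent-3-en-1-yl)oxy]methyl}benzene F2. Schenck ene photooxygenation (O2, tetraphenylporphyrin, hν) and chromatographic removal of the tertiary regioisomer give the racemic secondary allylic hydroperoxide F3. Lewis-acid-catalysed opening of 6 at its tertiary carbon by this hydroperoxide (Yb(OTf)3 or TMSOTf, Et2O, low temperature), again with inversion, gives 16 together with the (3R)-epimer of 16 F4, which is removed by chromatography. The route is rejoined at 16.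

Step 23 (dienyl olefination). The lactone may be enolised, with β-elimination of the peroxide, during the warm-up that phosphate loss requires. Control of the new alkene geometry may also be incomplete. The fallback builds the last alkene by metathesis and joins the triene by cross-coupling, and it sets out from aldehyde 26. A fast, cold Wittig methylenation gives the 6-(dec-9-en-1-yl) peroxylactone F5. Cross-metathesis with vinylboronic acid pinacol ester (Hoveyda–Grubbs II) gives the (E)-alkenyl pinacol boronate F6. Suzuki–Miyaura coupling (Pd(dppf)Cl2, aq. K3PO4, THF, rt) then uses (1E,3E)-1-iodohexa-1,3-diene F7, prepared apart from any peroxide by Takai iodo-olefination of (E)-pent-2-enal, and joins the two geometrically defined halves. The route is rejoined at 32.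

Further compounds
F1 | step 13 | tert-butyl{[(10S,11Z)-10-({(3S)-5-[(4-methoxybenzyl)oxy]-2-methylpent-1-en-3-yl}peroxy)-10-methylheptadeca-11,16-dien-1-yl]oxy}diphenylsilane | CC(C)(C)[Si](c1ccccc1)(c1ccccc1)OCCCCCCCCC[C@@](C)(/C=C\CCCC=C)OO[C@@H](CCOCc1ccc(OC)cc1)C(C)=C
F2 | step 10 | 1-methoxy-4-{[(4-methylpent-3-en-1-yl)oxy]methyl}benzene | CC(C)=CCCOCc1ccc(OC)cc1
F3 | step 10 | rac-1-{[(3-hydroperoxy-4-methylpent-4-en-1-yl)oxy]methyl}-4-methoxybenzene | CC(=C)C(OO)CCOCc1ccc(OC)cc1
F4 | step 10 | (3R)-epimer of 16 at the peroxy methine C3 | CC(C)(C)[Si](c1ccccc1)(c1ccccc1)OCCCCCCCCC[C@](C)(OO[C@H](CCOCc1ccc(OC)cc1)C(C)=C)[C@H](O)CO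
F5 | step 23 | (3S,4S,6S)-6-(dec-9-en-1-yl)-4,6-dimethyl peroxylactone | C=CCCCCCCCC[C@@]1(C)C[C@]2(C)OC(=O)C[C@@H]2OO1
F6 | step 23 | (3S,4S,6S)-4,6-dimethyl-6-[(9E)-10-(4,4,5,5-tetramethyl-1,3,2-dioxaborolan-2-yl)dec-9-en-1-yl] peroxylactone | CC1(C)OB(/C=C/CCCCCCCC[C@@]2(C)C[C@]3(C)OC(=O)C[C@@H]3OO2)OC1(C)C
F7 | step 23 | (1E,3E)-1-iodohexa-1,3-diene | CC/C=C/C=C/I
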